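## Retrosynthetic overview
1. Manniflavanone comes from its nona-O-TBS ether by one global desilylation.
2. The key disconnection is the inter-unit C3–C8'' bond. A C8'' aryl radical (from an 8-iodotaxifolin silyl ether) adds to C3 of a flavanone silyl enol ether in one visible-light photoredox step.
3. The iodide comes from (+)-taxifolin by silylation and C8 iodination, so C2''/C3'' are bought. The enol silane comes from eriodictyol in one exhaustive silylation.
4. Ring order: all six rings are bought intact and none is built. The coupling gives a pair of 2,3-trans diastereomers. The upper C ring is then opened and re-closed (retro-oxa-Michael/oxa-Michael) next to the fixed taxifolin unit, which channels the pair into the (2R,3S) series.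

Numbering: unprimed = upper (eriodictyol-type) unit, double-primed = lower (taxifolin-type) unit. The target SMILES decodes as (2R,3S,2''R,3''R), with both C rings 2,3-trans.

Assumption: commercial eriodictyol is used as the racemate, and its C2 configuration is never relied on.

## Route

**Step 1**
Reactants: 1, (+)-(2R,3R)-taxifolin
Product: 2, (2R,3R)-3,5,7,3',4'-penta-O-TBS-taxifolin
Conditions: TBSOTf (7 equiv), 2,6-lutidine (10 equiv), CH2Cl2, −20 → 23 °C
Reagents that add atoms: TBSOTf, CC(C)(C)[Si](C)(C)OS(=O)(=O)C(F)(F)F
Why: This is O-silylation, where the silyl triflate also caps the H-bonded 5-OH and the hindered 3-OH, and the weak hindered base neither enolises C3 nor opens the C ring, so both stereocentres are kept.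

**Step 2**
Reactants: 2, penta-O-TBS-taxifolin
Product: 3, (2R,3R)-8-iodo-3,5,7,3',4'-penta-O-TBS-taxifolin
Conditions: NIS (1.1 equiv), AgNTf2 (5 mol %), CH2Cl2, 0 → 23 °C, dark
Reagents that add atoms: N-iodosuccinimide, O=C1CCC(=O)N1I
Why: This is electrophilic aromatic iodination; C8 is ortho/ortho/para to three O-donors and flanked by only one OTBS, C6 is buried between two OTBS groups, and ring B is less activated (the usual C8 preference of fully O-protected 5,7-dioxygenated flavonoids), with no stereocentre touched.

**Step 3**
Reactants: 4, (±)-eriodictyol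
Product: 5, (±)-2-[3,4-bis(TBSO)phenyl]-4,5,7-tris(TBSO)-2H-chromene (flavanone TBS enol ether)
Conditions: TBSOTf (6.5 equiv), Et3N (9 equiv), CH2Cl2, −78 → 0 °C; Et3N-deactivated SiO2
Reagents that add atoms: TBSOTf, CC(C)(C)[Si](C)(C)OS(=O)(=O)C(F)(F)F
Why: Phenol silylation plus soft enolisation (R3SiOTf/amine) gives the enol silane without a free enolate, so E1cB opening to the chalcone is avoided, and C2 stays racemic.

**Step 4 (key step)**
Reactants: 3, 8-iodo-penta-O-TBS-taxifolin (1 equiv); 5, flavanone TBS enol ether (3 equiv)
Product: 6, nona-O-TBS-3,8''-biflavanone, obtained as the unseparated mixture of its two 2,3-trans diastereomers, (2R,3S,2''R,3''R) and (2S,3R,2''R,3''R); C2''/C3'' are fixed and roughly 1:1 at C2/C3 is assumed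
Conditions: 10-phenylphenothiazine (5 mol %), 2,6-lutidine (1.5 equiv), t-BuOH (2 equiv), degassed PhCF3/MeCN 1:1 (0.5 M in 5), 390 nm LED, 20 °C; SiO2 only to remove excess 5 and any 2
Reagents that add atoms: none (all product atoms come from 3 and 5; I and one TBS leave as lutidinium iodide and t-BuOTBS)
Why: Proposed new method: a redox-neutral radical–polar crossover α-arylation of a cyclic flavanone enol silane with a hindered, electron-rich aryl iodide, in which the excited catalyst (about −2.1 V vs SCE) cleaves only the C–I bond of 3 (5 is not reducible and is transparent at 390 nm), the C8'' σ-radical adds to the electron-rich C3 of either enantiomer of 5 on the face anti to its C2 aryl group (which sets 2,3-trans in both diastereomers but not the sense relative to the lower unit), the resulting benzylic α-siloxy radical (Eox below 0 V) is oxidised by the catalyst radical cation (+0.68 V, too weak to oxidise any arene present), and the siloxycarbenium ion loses TBS to give the ketone; the closest known reactions are photoredox Meerwein-type α-arylation of enol acetates with arenediazonium salts and phenothiazine-photocatalysed reduction of aryl iodides, neither shown on flavanone enol silanes, 2,6-dioxygenated aryl iodides or a biflavanoid linkage.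
Note: The high concentration of 5 is needed to outrun solvent H-abstraction and 1,5-H transfer from SiMe. The hydrodeiodination by-product 2 goes back to step 2, and unreacted 5 is recovered.

**Step 5 (stereoconvergence)**
Reactants: 6, nona-O-TBS-3,8''-biflavanone (diastereomer mixture)
Product: 7, (2R,3S,2''R,3''R)-nona-O-TBS-manniflavanone (single diastereomer)
Conditions: DBU (0.2 equiv), 4 Å MS, PhMe, 40 °C to constant dr; AcOH quench; SiO2 separation; the (2S,3R) fraction is put back through the same conditions (2–3 cycles)
Reagents that add atoms: none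
Why: This is base-catalysed retro-oxa-Michael/oxa-Michael (flavanone–chalcone) equilibration, in which only the α-aryl ketone C3–H is acidic enough for DBU, the ring-opened α-aryl-2'-oxidochalcone has no stereocentre left in the upper unit and re-closes (favoured by its 6'-OTBS) to the two trans isomers, and the (2''R,3''R) unit is the only stereochemical reference because the bulky 7''-OTBS turns C2/C4 toward O1''/C2''; C2''/C3'' survive because C3''–H is about 5 pK units less acidic and the quinone-methide route is blocked by silylation.
Note: The thermodynamic bias is expected to be modest. All material reaches 7 because the unwanted isomer is continually re-equilibrated, not because of a high single-pass dr.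

**Step 6**
Reactants: 7, (2R,3S,2''R,3''R)-nona-O-TBS-manniflavanone
Product: 8, manniflavanone
Conditions: HF·pyridine (excess), pyridine/THF, 0 → 23 °C, Ar; Me3SiOMe quench; Sephadex LH-20
Reagents that add atoms: none
Why: Fluoride cleaves the Si–O bonds (global desilylation) in an acidic medium where neither flavanone enolises or ring-opens and the catechols do not autoxidise, so all four stereocentres are retained.

## Compound list
1 | (+)-(2R,3R)-taxifolin | O=C1c2c(O)cc(O)cc2O[C@H](c2ccc(O)c(O)c2)[C@H]1O | starting material
2 | (2R,3R)-penta-O-TBS-taxifolin | O=C1c2c(O[Si](C)(C)C(C)(C)C)cc(O[Si](C)(C)C(C)(C)C)cc2O[C@H](c2ccc(O[Si](C)(C)C(C)(C)C)c(O[Si](C)(C)C(C)(C)C)c2)[C@H]1O[Si](C)(C)C(C)(C)C | intermediate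
3 | (2R,3R)-8-iodo-penta-O-TBS-taxifolin | O=C1c2c(O[Si](C)(C)C(C)(C)C)cc(O[Si](C)(C)C(C)(C)C)c(I)c2O[C@H](c2ccc(O[Si](C)(C)C(C)(C)C)c(O[Si](C)(C)C(C)(C)C)c2)[C@H]1O[Si](C)(C)C(C)(C)C | intermediate
4 | (±)-eriodictyol | O=C1CC(c2ccc(O)c(O)c2)Oc2cc(O)cc(O)c12 | starting material
5 | (±)-eriodictyol tetra-O-TBS ether 4-TBS enol ether | CC(C)(C)[Si](C)(C)OC1=CC(c2ccc(O[Si](C)(C)C(C)(C)C)c(O[Si](C)(C)C(C)(C)C)c2)Oc2cc(O[Si](C)(C)C(C)(C)C)cc(O[Si](C)(C)C(C)(C)C)c12 | intermediate
6 | nona-O-TBS-3,8''-biflavanone, mixture of the (2R,3S) and (2S,3R) 2,3-trans diastereomers, (2''R,3''R) fixed (C2/C3 left undefined in the SMILES) | O=C1c2c(O[Si](C)(C)C(C)(C)C)cc(O[Si](C)(C)C(C)(C)C)c(C3C(=O)c4c(O[Si](C)(C)C(C)(C)C)cc(O[Si](C)(C)C(C)(C)C)cc4OC3c3ccc(O[Si](C)(C)C(C)(C)C)c(O[Si](C)(C)C(C)(C)C)c3)c2O[C@H](c2ccc(O[Si](C)(C)C(C)(C)C)c(O[Si](C)(C)C(C)(C)C)c2)[C@H]1O[Si](C)(C)C(C)(C)C | intermediate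
7 | (2R,3S,2''R,3''R)-nona-O-TBS-manniflavanone | O=C1c2c(O[Si](C)(C)C(C)(C)C)cc(O[Si](C)(C)C(C)(C)C)c([C@@H]3C(=O)c4c(O[Si](C)(C)C(C)(C)C)cc(O[Si](C)(C)C(C)(C)C)cc4O[C@H]3c3ccc(O[Si](C)(C)C(C)(C)C)c(O[Si](C)(C)C(C)(C)C)c3)c2O[C@H](c2ccc(O[Si](C)(C)C(C)(C)C)c(O[Si](C)(C)C(C)(C)C)c2)[C@H]1O[Si](C)(C)C(C)(C)C | intermediate
8 | manniflavanone | O=C1c2c(O)cc(O)c([C@@H]3C(=O)c4c(O)cc(O)cc4O[C@H]3c3ccc(O)c(O)c3)c2O[C@H](c2ccc(O)c(O)c2)[C@H]1O | target

## Summary
Total steps: 6.

Longest linear sequence: 5 (1→2→3→6→7→8). The branch 4→5 is one step.

Steps most likely to fail: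

1. **Step 4 (new photoredox coupling).**
   - Risks: hydrodeiodination (solvent or SiMe H-transfer), H-abstraction from C2–H of 5, and steric congestion at C8''.
   - Fallback (known chemistry): switch to two-electron coupling and build the upper C ring afterwards.
     - Carry out a Pd/P(t-Bu)3, Bu3SnF-promoted (tin-enolate type) α-arylation of the TMS enol ether of 2,4,6-tris(TBSO)acetophenone with 3 to give the deoxybenzoin.
     - Unmask one ortho-phenol, then run the classical piperidine Knoevenagel/oxa-Michael annulation with 3,4-bis(TBSO)benzaldehyde. This gives the trans-2,3-diarylchromanone, which is 6 and rejoins the route at step 5.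

2. **Step 5 (C2/C3 convergence).**
   - Risks: the thermodynamic bias may be small or unfavourable, the two diastereomers may be hard to separate, and DBU may erode the aryl silyl ethers over repeated cycles.
   - Fallback: buy the C2 configuration instead.
     - Epimerise (−)-epicatechin at C2 in hot water to (−)-catechin and protect it.
     - Oxidise C4 (DDQ/H2O, then Dess–Martin), remove the 3-oxygen with SmI2 in the presence of a proton source, and soft-enolise to (2R)-5.
     - In step 4 this enantiomer gives 7 directly by anti addition, and step 5 is dropped. The cost is about five extra steps.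

3. **Step 2 (C8 versus C6 or B-ring iodination, lability of 5-OTBS).**
   - Fallback: start from (+)-catechin. Its per-O-protected form undergoes the well-established C8-selective NBS bromination.
   - Then install the C4 ketone (DDQ/H2O, then Dess–Martin) to reach the 8-halotaxifolin derivative. The cost is two extra steps, with the same bought stereocentres.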